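**Strategy.** The γ-lactone is numbered as a 5-oxooxolane (O1, C2 bearing the chain, C3 bearing CO2H, C4, C5=O) and is cut at C4–C5 and C2–C3. This exploits two features: O1 already joins C5 and C2, so both can arrive as one ClCH(R)–O–C(=O) unit, and C3–C4 is an acrylate unit. In the key step an alkoxycarbonyl radical from a racemic 1-chloroalkyl N-phthalimidoyl oxalate adds to a chiral N-acryloyl oxazolidinone; the zinc enolate formed then closes on the epimerising O–CHCl carbon. This formal (3+2) radical–polar crossover annulation funnels both chloride epimers into the trans-lactone. The exocyclic methylene is added last.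

Key step: step 6

Remark on the chemistry: the target is read as the trans-(2R,3S) lactone in the numbering above; the chloride-bearing carbon of 7 and 11 is racemic by design and is written without configuration.

Step 1
Reactants: 1 16-hydroxyhexadecanoic acid
Product: 2 methyl 16-hydroxyhexadecanoate
Conditions: MeOH (solvent), H2SO4 (cat.), reflux
Reagents that add atoms: methanol, CO
Why: Fischer esterification in a large excess of methanol should outcompete self-esterification of the hydroxy acid; the methyl ester masks the distal acid until step 7.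

Step 2
Reactants: 2 methyl 16-hydroxyhexadecanoate
Product: 3 methyl 16-oxohexadecanoate
Conditions: TEMPO (10 mol %), PhI(OAc)2 (1.1 equiv), CH2Cl2, rt
Reagents that add atoms: none
Why: TEMPO/PhI(OAc)2 (oxoammonium) oxidation of a primary alcohol should stop at the aldehyde and leave the ester untouched.

Step 3
Reactants: 4 N-hydroxyphthalimide; 5 oxalyl chloride
Product: 6 chloro N-phthalimidoyl oxalate (1,3-dioxoisoindolin-2-yl chlorooxoacetate)
Conditions: 5 (5 equiv), THF, −78 °C → rt, then evaporation; used crude
Reagents that add atoms: none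
Why: O-acylation of the N-hydroxy imide by excess oxalyl chloride should stop at the mono-acid chloride, the standard reagent for making N-phthalimidoyl oxalates.

Step 4
Reactants: 3 methyl 16-oxohexadecanoate; 6 chloro N-phthalimidoyl oxalate
Product: 7 methyl 16-chloro-16-({[(1,3-dioxoisoindolin-2-yl)oxy](oxo)acetyl}oxy)hexadecanoate (racemic at C16)
Conditions: ZnCl2 (5 mol %), 4 Å MS, CH2Cl2, −20 → 0 °C; filtered and used crude
Reagents that add atoms: none
Why: Lewis-acid-catalysed addition of an acyl chloride across an aldehyde C=O (1-chloroalkyl ester formation) should join the former aldehyde oxygen to the oxalyl carbon and put chloride on the former aldehyde carbon; the new O–CHCl centre forms racemic, which the key step tolerates.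

Step 5
Reactants: 8 (R)-4-benzyl-1,3-oxazolidin-2-one; 9 acryloyl chloride
Product: 10 (R)-3-acryloyl-4-benzyl-1,3-oxazolidin-2-one
Conditions: Et3N (1.3 equiv), LiCl (1.2 equiv), THF, −20 °C → rt, trace BHT
Reagents that add atoms: none
Why: LiCl/Et3N-mediated N-acylation of the oxazolidinone avoids strong base and so should limit polymerisation of the acrylate.

Step 6
Reactants: 7 methyl 16-chloro-16-({[(1,3-dioxoisoindolin-2-yl)oxy](oxo)acetyl}oxy)hexadecanoate; 10 (R)-3-acryloyl-4-benzyl-1,3-oxazolidin-2-one
Product: 12 (4R)-4-benzyl-3-{[(2R,3S)-2-(15-methoxy-15-oxopentadecyl)-5-oxooxolan-3-yl]carbonyl}-1,3-oxazolidin-2-one, via open-chain chlorozinc enolate 11 (not isolated)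
Conditions: 7 added slowly to Zn dust (3 equiv), NiCl2·glyme (10 mol %), LiCl (3 equiv), 10 (2 equiv), MeCN/THF, 0 °C → rt, Ar; aq. NH4Cl work-up
Reagents that add atoms: zinc, [Zn]; lithium chloride, [Li+].[Cl-] (both end up only in intermediate 11)
Why: Proposed new method: Ni/Zn single-electron reduction of the N-phthalimidoyl oxalate in 7 should expel phthalimide and CO2 and leave the alkoxycarbonyl radical ClCH(R)O–C(=O)•, which adds to the CH2 terminus of 10 (C4–C5 bond); reduction of the α-imide radical gives the chelated (Z)-zinc enolate 11, which alkylates its own O–CHCl carbon (C2–C3 bond). The closest known reaction types are the conjugate addition of alkoxycarbonyl radicals generated from N-phthalimidoyl oxalates, Ni/Zn reductive Giese additions of redox-active esters, radical–polar crossover cyclisations that end in an intramolecular SN2 step, and the alkylation of Evans enolates with α-halo ethers. The lactone ring closes in the polar 5-(enolexo)-exo-tet mode through the s-cis rotamer of the ester tether. C3 is controlled by the (R)-benzyl oxazolidinone, whose benzyl group blocks one face of the enolate so that C–C bond formation gives 3S; C2 is controlled by the ring closure itself, which places the chain trans to the acyl group and so gives 2R. Because Zn(II)/chloride exchange epimerises the 1-chloroalkyl ester carbon, both C–Cl epimers of 11 should drain into the same trans-lactone (dynamic stereoconvergence). The step needs radical addition to outrun decarboxylation of the alkoxycarbonyl radical and ring closure to outrun protonation of 11, which excess 10, slow addition of 7, an aprotic medium and the oxocarbenium-like reactivity of the chloroalkyl ester are meant to secure.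

Step 7
Reactants: 12 (4R)-4-benzyl-3-{[(2R,3S)-2-(15-methoxy-15-oxopentadecyl)-5-oxooxolan-3-yl]carbonyl}-1,3-oxazolidin-2-one
Product: 14 (2R,3S)-2-(14-carboxytetradecyl)-5-oxooxolane-3-carboxylic acid, via ring-opened trilithium salt 13 (not isolated)
Conditions: LiOH·H2O (6 equiv), 30% H2O2 (8 equiv), THF/H2O 3:1, 0 °C → rt; Na2SO3; then 2 M HCl to pH 1, rt
Reagents that add atoms: lithium hydroxide, [Li+].[OH-]; hydrogen peroxide, OO
Why: Evans LiOOH cleavage should remove the auxiliary at the exocyclic carbonyl without touching C3, while the same hydroxide saponifies the methyl ester and opens the lactone to 13; acidification relactonises to the five-membered ring with both stereocentres retained.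

Step 8
Reactants: 14 (2R,3S)-2-(14-carboxytetradecyl)-5-oxooxolane-3-carboxylic acid
Product: 16 (2R,3S)-2-(14-carboxytetradecyl)-4-methylidene-5-oxooxolane-3-carboxylic acid (target), via α-carboxy lactone 15 (not isolated)
Conditions: MeOMgOCO2Me (Stiles' reagent, 2 M in DMF, ca. 40 equiv), 135 °C; cold 6 M HCl work-up; then 37% aq. CH2O, N-methylaniline, NaOAc, AcOH, rt
Reagents that add atoms: formaldehyde, C=O; methyl magnesium carbonate, COC(=O)O[Mg]OC (its CO2 unit ends up only in intermediate 15)
Why: Stiles carboxylation of the lactone α-CH2 followed by decarboxylative Mannich methylenation is the established endgame for paraconic acids; the C3 carboxylate keeps C3–H from being deprotonated, so neither Stobbe-type ring opening nor loss of the trans C2/C3 relationship is expected, and no stereocentre is formed.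

**Compound list**

1 | 16-hydroxyhexadecanoic acid | OC(=O)CCCCCCCCCCCCCCCO | starting material
2 | methyl 16-hydroxyhexadecanoate | COC(=O)CCCCCCCCCCCCCCCO | intermediate
3 | methyl 16-oxohexadecanoate | COC(=O)CCCCCCCCCCCCCCC=O | intermediate
4 | N-hydroxyphthalimide | ON1C(=O)c2ccccc2C1=O | starting material
5 | oxalyl chloride | ClC(=O)C(=O)Cl | starting material
6 | chloro N-phthalimidoyl oxalate | O=C(Cl)C(=O)ON1C(=O)c2ccccc2C1=O | intermediate
7 | methyl 16-chloro-16-({[(1,3-dioxoisoindolin-2-yl)oxy](oxo)acetyl}oxy)hexadecanoate (racemic) | COC(=O)CCCCCCCCCCCCCCC(Cl)OC(=O)C(=O)ON1C(=O)c2ccccc2C1=O | intermediate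
8 | (R)-4-benzyl-1,3-oxazolidin-2-one | O=C1N[C@H](Cc2ccccc2)CO1 | starting material
9 | acryloyl chloride | C=CC(=O)Cl | starting material
10 | (R)-3-acryloyl-4-benzyl-1,3-oxazolidin-2-one | C=CC(=O)N1[C@H](Cc2ccccc2)COC1=O | intermediate
11 | chlorozinc (Z)-enolate of (4R)-4-benzyl-3-{4-[(1-chloro-16-methoxy-16-oxohexadecyl)oxy]-4-oxobutanoyl}-1,3-oxazolidin-2-one | COC(=O)CCCCCCCCCCCCCCC(Cl)OC(=O)C/C=C(\O[Zn]Cl)N1[C@H](Cc2ccccc2)COC1=O | intermediate (not isolated)
12 | (4R)-4-benzyl-3-{[(2R,3S)-2-(15-methoxy-15-oxopentadecyl)-5-oxooxolan-3-yl]carbonyl}-1,3-oxazolidin-2-one | C1C(=O)O[C@H](CCCCCCCCCCCCCCC(=O)OC)[C@H]1C(=O)N2[C@H](Cc3ccccc3)COC2=O | intermediate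
13 | trilithium (2S,3R)-2-(carboxylatomethyl)-3-hydroxyoctadecanedioate | [Li+].[Li+].[Li+].[O-]C(=O)C[C@H](C(=O)[O-])[C@H](O)CCCCCCCCCCCCCCC(=O)[O-] | intermediate (not isolated)
14 | (2R,3S)-2-(14-carboxytetradecyl)-5-oxooxolane-3-carboxylic acid | C1C(=O)O[C@H](CCCCCCCCCCCCCCC(=O)O)[C@H]1C(=O)O | intermediate
15 | (2R,3S)-2-(14-carboxytetradecyl)-5-oxooxolane-3,4-dicarboxylic acid (C4 epimers) | OC(=O)C1C(=O)O[C@H](CCCCCCCCCCCCCCC(=O)O)[C@H]1C(=O)O | intermediate (not isolated)
16 | (2R,3S)-2-(14-carboxytetradecyl)-4-methylidene-5-oxooxolane-3-carboxylic acid | C=C1C(=O)O[C@H](CCCCCCCCCCCCCCC(=O)O)[C@H]1C(=O)O | target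

**Step count.** Total: 8 steps. Longest linear sequence: 6 steps (1, 2, 4, 6, 7, 8).

**Steps most likely to fail**

1. Step 6 (proposed new method). What may go wrong:
 - loss of CO2 from the alkoxycarbonyl radical before it adds to 10;
 - reductive activation of the C–Cl bond instead of the N–O bond;
 - protonation or oligomerisation of enolate 11 before ring closure;
 - poor facial selectivity if the zinc enolate is only weakly chelated;
 - enolisation of 12 followed by β-elimination of the lactone carboxylate.

 Fallback, known chemistry only, setting out from 8 and 3: N-acylation of lithiated 8 (n-BuLi, THF, −78 °C) with succinic anhydride gives 4-[(4R)-4-benzyl-2-oxo-1,3-oxazolidin-3-yl]-4-oxobutanoic acid F1. Oxalyl chloride with catalytic DMF converts it into the acid chloride 4-[(4R)-4-benzyl-2-oxo-1,3-oxazolidin-3-yl]-4-oxobutanoyl chloride F2. ZnCl2-catalysed addition of F2 across the aldehyde of 3 gives the 1-chloroalkyl succinate 1-chloro-16-methoxy-16-oxohexadecyl 4-[(4R)-4-benzyl-2-oxo-1,3-oxazolidin-3-yl]-4-oxobutanoate F3, which is also the protonated form of 11. NaHMDS with catalytic NaI in THF at −78 °C then closes F3 by intramolecular Evans enolate alkylation, and the sequence comes back to the route at 12. A cascade that stalls at the open-chain stage can be finished the same way. In this fallback the C4–C5 bond is bought with succinic anhydride instead of being made in the annulation.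

2. Step 4. What may go wrong: reversal or hydrolysis of the 1-chloroalkyl oxalate, enolisation and self-condensation of the aldehyde under ZnCl2, or decomposition of the bulky acid chloride 6 before it adds.

 Fallback, setting out from 3: the order of assembly is changed. Oxalyl chloride 5 itself (excess, ZnCl2 cat., CH2Cl2, −20 °C) is added across the aldehyde to give methyl 16-chloro-16-[(chlorooxoacetyl)oxy]hexadecanoate F4. The remaining acid chloride is then esterified with N-hydroxyphthalimide 4 and pyridine at −40 °C, and the sequence comes back to the route at 7.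

3. Step 8. What may go wrong: incomplete α-carboxylation of the dianionic substrate at 135 °C, migration of the new exocyclic double bond into the ring, or conjugate addition of the amine to the product.

 Fallback, setting out from 14: Fischer esterification (MeOH, H2SO4) gives methyl (2R,3S)-2-(15-methoxy-15-oxopentadecyl)-5-oxooxolane-3-carboxylate F5. NaH and ethyl formate in Et2O formylate the lactone α-CH2 to give the sodium enolate of the 4-formyl lactone F6. Paraformaldehyde in THF at reflux then gives, with loss of formate, methyl (2R,3S)-2-(15-methoxy-15-oxopentadecyl)-4-methylidene-5-oxooxolane-3-carboxylate F7. Hydrolysis of both methyl esters with 6 M HCl in dioxane at reflux brings the sequence back to the route at 16.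

**Further compounds**

F1 | step 6 | 4-[(4R)-4-benzyl-2-oxo-1,3-oxazolidin-3-yl]-4-oxobutanoic acid | OC(=O)CCC(=O)N1[C@H](Cc2ccccc2)COC1=O
F2 | step 6 | 4-[(4R)-4-benzyl-2-oxo-1,3-oxazolidin-3-yl]-4-oxobutanoyl chloride | ClC(=O)CCC(=O)N1[C@H](Cc2ccccc2)COC1=O
F3 | step 6 | 1-chloro-16-methoxy-16-oxohexadecyl 4-[(4R)-4-benzyl-2-oxo-1,3-oxazolidin-3-yl]-4-oxobutanoate | COC(=O)CCCCCCCCCCCCCCC(Cl)OC(=O)CCC(=O)N1[C@H](Cc2ccccc2)COC1=O
F4 | step 4 | methyl 16-chloro-16-[(chlorooxoacetyl)oxy]hexadecanoate | COC(=O)CCCCCCCCCCCCCCC(Cl)OC(=O)C(=O)Cl
F5 | step 8 | methyl (2R,3S)-2-(15-methoxy-15-oxopentadecyl)-5-oxooxolane-3-carboxylate | C1C(=O)O[C@H](CCCCCCCCCCCCCCC(=O)OC)[C@H]1C(=O)OC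
F6 | step 8 | sodium enolate of methyl (2R,3S)-4-formyl-2-(15-methoxy-15-oxopentadecyl)-5-oxooxolane-3-carboxylate | [Na+].[O-]C=C1C(=O)O[C@H](CCCCCCCCCCCCCCC(=O)OC)[C@H]1C(=O)OC
F7 | step 8 | methyl (2R,3S)-2-(15-methoxy-15-oxopentadecyl)-4-methylidene-5-oxooxolane-3-carboxylate | C=C1C(=O)O[C@H](CCCCCCCCCCCCCCC(=O)OC)[C@H]1C(=O)OC
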